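Slowness is what you notice first. In teal, by its forward rate at the charged concentrations, complex with one exchanged has a half-life of 7.2 d towards complex with two exchanged, longer than the run of 2.5 d. But it also decays to side product, with a half-life of 0.93 h, which is far shorter. So the question for the next run is which charge to change.

| setting | teal | grey | amber |
|---|---|---|---|
| starting complex | 0.80 M | 0.80 M | 0.80 M |
| incoming ligand | 0.800 M | 0.800 M | 0.800 M |
| leaving ligand | 0.800 M | 0.960 M | 1.20 M |
| time | 2.5 d | 2.5 d | 2.5 d |

    complex with one exchanged + incoming ligand ⇌ leaving ligand + complex with two exchanged (K1 = 0.68, k1 = 0.00504 M⁻¹ h⁻¹)
    complex with four exchanged + incoming ligand ⇌ idle adduct, settled at all times (K2 = 2.1 M⁻¹)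
    complex with three exchanged + incoming ligand ⇌ leaving ligand + complex with four exchanged (K3 = 0.38, k3 = 0.00166 M⁻¹ h⁻¹)
    complex with one exchanged → side product (k4 = 0.743 h⁻¹)
    complex with two exchanged + incoming ligand ⇌ leaving ligand + complex with three exchanged (K5 = 9.7, k5 = 0.00450 M⁻¹ h⁻¹)
    starting complex + incoming ligand ⇌ leaving ligand + complex with one exchanged (K6 = 0.36, k6 = 0.0360 M⁻¹ h⁻¹)

- which of the two there is more of at the end, teal (complex with four exchanged / side product)
- which of the two there is more of at the end, grey (complex with four exchanged / side product)
- which of the two there is more of at the end, amber (complex with four exchanged / side product)
- final complex with four exchanged, as a percentage of the starting complex charged, in teal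
- final complex with four exchanged, as a percentage of the starting complex charged, in grey
- final complex with four exchanged, as a percentage of the starting complex charged, in amber

Divide the two rates. The concentration of complex with one exchanged cancels, but incoming ligand stays in the ratio, so the ratio moves as that ligand is used. Call φ the pass-on share, the forward exchange rate of complex with one exchanged over its rate of decay to side product, with incoming ligand as charged 0.543 %. This is a selectivity factor: 0.00504 M⁻¹ h⁻¹ times 0.800 M of incoming ligand, over 0.743 h⁻¹. The three flasks share that charge, so they share φ at the start. Leaving ligand does not enter this forward share, so I would not charge more of it to change φ. Incoming ligand is the charge to vary.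

Beyond that branch, complex with two exchanged has a forward half-life of 8.0 d in teal, longer than the run. I therefore commit to side product over complex with four exchanged in each flask. I also expect what lies past the first complex to stay under φ of the side product. That is a ceiling, and it gives no figure for complex with four exchanged.

The forecast does give one: <0.001 % in teal, <0.001 % in grey and <0.001 % in amber, with side product, side product and side product ahead, because “side product takes nearly everything that reaches it”.

The simulation gives side product in teal at 59.2 %, side product in grey at 58.8 % and side product in amber at 58.1 %. Complex with four exchanged stands at 0 %, 0 % and 0 %.

In grey, starting complex fell to 57.3 % at 1.25 d and 40.5 % at 2.50 d, while the decay to side product ran and side product reached 58.8 %. Complex with one exchanged stood at 1.12 %, then 0.544 %, its making over its using-up being 0.973 at the end. As a reading, complexes with two and three exchanged together hold 0.255 % of the side product in grey, below φ, about half of it.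

Now take the flask like grey but with 1.4 M of incoming ligand. There φ is 0.950 %, and the same fraction of it gives 0.446 %. Computed, complexes with two and three exchanged hold 0.470 % of that flask's 81.0 % side product, and complex with four exchanged stands at 0 %.

(Its constants are assumed; the rest is arithmetic.)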